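## The problem

Vidalol B (17) consists of three benzene rings joined by two CH2 bridges. Ring B is a fully substituted 2-bromophloroglucinol (OH at B1, B3 and B5, Br at B2) that carries at B4 and B6 two identical 2,3-dibromo-4,5-dihydroxybenzyl groups, rings A and C (C1 bridge, C2 and C3 Br, C4 and C5 OH, C6 H). The molecule has a mirror plane through B2 and B5 and no stereocentre, so any stereocentre created on the way is temporary, controls nothing and must be erased. The real task is regiochemical: in each outer ring C2 and C3 must be brominated while C6 stays free, although C6 is also ortho to an oxygen and, once C2 carries bromine, differs little from C3 toward an electrophile. The free compound is fragile, since two catechols and a phloroglucinol are easily oxidized to quinones and the bridges are benzylic bonds to a trioxygenated ring that strong acid or ipso attack can break; the seven phenols are therefore best unveiled last. Once aryl bromides are present, alkyllithium reagents, dissolving metals and catalytic hydrogenation are excluded. The feature that invites a ring-forming approach is the pattern of each outer ring: the oxygen-bearing carbons C4 and C5 are adjacent and lie para and meta to C1, so the ring divides into a four-carbon unit C6=C1–C2=C3, a butadiene carrying the bridge at its 2-position, and a two-carbon unit C4–C5 with both oxygens on one side. Because rings A and C are identical, both can be built in one operation on a ring B scaffold that already carries its bromine.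

## Retrosynthesis

The last bonds to be cut are the seven O–CH3 bonds of the heptamethyl ether 16. Keeping every phenol masked to the end is preferred to any earlier unveiling, because free catechols and a free phloroglucinol would not survive the brominations and the strong base that precede. 16 is no simpler in skeleton than 17, but it is stable to air, base and chromatography. The forward step only has to cleave aryl methyl ethers with a Lewis acid beside aryl bromides.

In 16 the two C3–Br bonds are cut next, which leads through the dilithio species 15 to tribromide 14. The neighbouring option, to bring in both bromines of each outer ring by electrophilic substitution, is shorter but unsafe. After C2 is brominated, C3 (ortho to bromine) and C6 (ortho to the bridge) are each ortho to one oxygen and differ little, so mixtures and overbromination are to be expected. C3–H is, however, the only hydrogen flanked by a bromine and a methoxy group, so acidity distinguishes it. The forward step must deprotonate there with a hindered amide base at low temperature, leave three aryl bromides intact, and trap the anion with a bromine donor.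

The two C2–Br bonds of 14 are then cut to give 13. Here electrophilic substitution is reliable: ring B has no free position, and in a 4-alkyl-1,2-dimethoxybenzene the carbon para to the C5 methoxy group and ortho to the alkyl group (C2) is the innate site. The bromine of ring B is not cut at all. It is carried from the first compound, so that ring B has no free position left once both arms are attached.

13 is the tetramethyl ether of bis-catechol 12 (four O–CH3 bonds). 12 is the enol form of the bis(cyclohex-4-ene-1,2-dione) 11, which comes by oxidation from the bis(cis-diol) 10, and 10 by methanolysis from the bis-carbonate 9. No skeletal bond is cut here. The sequence trades two aromatic rings for two cyclohexenes with cis oxygens, the form a cycloaddition can deliver. The forward direction needs a fourfold alcohol oxidation that reaches the dione, spontaneous tautomerization, and prompt methylation of air-sensitive 12.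

In 9 the bonds C3–C4 and C5–C6 of each cyclohexene are cut, four C–C bonds in all, which gives bis-diene 7 and two molecules of vinylene carbonate (8). The competing cut at the CH2–aryl bonds needs two separately prepared, fully brominated benzyl units. The cycloaddition cut builds both outer rings from commercial 8 and raises no regiochemical question, because 8 is symmetric. 7 has two rings and four stereocentres fewer than 9. The forward reaction must add one molecule of 8 to each unactivated 2-substituted diene unit at high temperature faster than the diene polymerizes.

Each diene unit of 7 loses its two terminal methylene carbons (the future C3 and C6) as one molecule of ethylene (6), which leaves bis-alkyne 5. 5 is cut at the two CH2–C(sp) bonds to the bis(chloromethyl) compound 3 and two molecules of ethynylmagnesium bromide (4). 3 is cut at the two aryl–CH2 bonds to 2-bromo-1,3,5-trimethoxybenzene (1) and two molecules of formaldehyde (2). Attaching a complete dienyl unit in one step was weighed against this, but it needs a less accessible organometallic reagent. The forward steps are an exhaustive chloromethylation of two equivalent positions, a copper-catalysed coupling, and an ethylene enyne cross-metathesis.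

## Roads not taken

Alternative 1: Ring B itself is cut into a four-carbon and a two-carbon piece, the cyclobutenone A1 and the ethoxyalkyne A2, each carrying a ready-made 2,3-dibromo-4,5-dimethoxybenzyl group. On heating, A1 would open to a vinylketene, add A2 in a [2+2] fashion, and pass through 4π opening, 6π closure and tautomerization to the phenol A3.

- Merits: all four outer-ring bromines are fixed from the start, the substitution order of ring B follows from the known regiochemistry of the annulation, and the single ring CH left in A3 is the obvious site for the last bromine. The route is convergent.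
- Weak points: A1 and A2 are each several steps from a dibrominated benzyl halide. An ethyl ynol ether such as A2 can lose ethylene on heating to give a ketene, in competition with the annulation. The ring closure forms a pentasubstituted benzene between two ortho-crowded benzyl groups.
- Comparison: this road is better than the chosen plan in bromine regiocontrol, which it has without any metalation. The chosen plan sets against it that both outer rings arise together on one scaffold from a commercial two-carbon unit, and that no thermally delicate partner is needed.

Alternative 2: Each outer ring is cut at C2–C3 and C6–C1, the complementary Diels–Alder partition, back to the bis(bromoynone) A4 and two molecules of the bis(silyloxy)diene A5. Cycloaddition would give the bis(cyclohexa-1,4-diene) A6.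

- Merits: an electron-poor ynone with an electron-rich diene is a matched pair that should react far below the temperature the chosen key step needs. The C2 bromine arrives on the dienophile. Desilylation of A6 would put each ring at the dione level, so aromatization needs no oxidant. The ketone bridge would steer a later bromination to C3.
- Weak points: A4 requires two acylations of ring B by a bromopropynoyl unit, the second on a deactivated ring. Bromoynones are labile toward nucleophiles, and the silyl enol ether units of A5 may add in a conjugate sense instead. Both bridges arrive as ketones and must be reduced to CH2 on hindered, bromine-bearing diaryl ketones.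
- Comparison: this road has the more favourable cycloaddition and one bromine pre-installed. The chosen plan has the bridges at the right oxidation level from the first step and robust intermediates throughout.

Alternative 3: Each outer ring is cut at CH2–C1 and C2–Br. Two equivalents of the aryne A8, released from the iodoaryl sulfonate A7 by halogen–magnesium exchange with i-PrMgCl, would be attacked at C1 by the bis(benzylic) Grignard reagent A9. The arylmagnesium formed at C2 would be quenched with a bromine donor to give A10, which is one ring B bromination away from 16.

- Merits: bridge and C2 bromine are set in one flask with the C3 bromine already in place, and the inductive effect of that bromine directs the nucleophile to C1. On paper this is the shortest road to 16.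
- Weak points: A9 is a double benzylic Grignard reagent of a very electron-rich arene and is prone to Wurtz coupling and polymer formation. Two aryne captures on one molecule compete with aryne oligomerization and with the exchange reagent. The 2-bromoarylmagnesium intermediate can itself lose magnesium bromide. A7 is a pentasubstituted benzene that needs its own multistep synthesis.
- Comparison: this road is better in step count and in regiocontrol. The chosen plan sets against it that it avoids organometallic intermediates of doubtful stability and uses reaction types of broad precedent at every step.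

Key step: step 4

Remark: 2-bromo-1,3,5-trimethoxybenzene (1) is taken as a commercial compound, so the bromine of ring B is a spectator from the first step.
Remark: steps 1 to 4 act once on each of the two equivalent arms, so one molecule of 1, 3, 5 or 7 takes up two molecules of the partner (2, 4, 6 or 8); in step 1 each new CH2Cl group also takes one HCl.
Remark: 9 and 10 are expected as two diastereomers that differ only in the relative orientation of the two cis-fused rings; one is drawn and the mixture is carried on, because step 6 removes all four stereocentres.

## Route

Step 1
Reactants: 1 2-bromo-1,3,5-trimethoxybenzene; 2 formaldehyde as paraformaldehyde (2 equiv)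
Product: 3 2-bromo-4,6-bis(chloromethyl)-1,3,5-trimethoxybenzene
Conditions: (CH2O)n (5 equiv), HCl (g), conc. aq HCl, AcOH, 50 °C
Reagents that add atoms: formaldehyde (second molecule), SMILES C=O; hydrogen chloride, SMILES Cl
Why: Blanc chloromethylation, in which each of the two equivalent free positions of 1 (both ortho and para to methoxy groups) takes up one CH2O and one HCl, as in the exhaustive halomethylation of 1,3,5-trimethoxybenzene. The bromine occupies the third position, so the product has no free ring carbon left, and a large excess of formaldehyde and HCl should keep diarylmethane formation by the intermediate benzylic chloride behind the second chloromethylation.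

Step 2
Reactants: 3 2-bromo-4,6-bis(chloromethyl)-1,3,5-trimethoxybenzene; 4 ethynylmagnesium bromide (2 equiv)
Product: 5 2-bromo-1,3,5-trimethoxy-4,6-di(prop-2-yn-1-yl)benzene
Conditions: HC≡CMgBr (5 equiv, 0.5 M in THF), CuCl (10 mol %), THF, 0 °C to rt; aq NH4Cl
Reagents that add atoms: ethynylmagnesium bromide (second molecule), SMILES C#C[Mg]Br
Why: Copper-catalysed coupling of a benzylic chloride with an alkynyl Grignard reagent (monovalent copper from CuCl), one acetylide replacing the chloride of each CH2Cl group. Excess reagent holds each new terminal alkyne as its magnesium acetylide, which suppresses isomerization to the allene, and the hindered aryl bromide is inert to Grignard and copper reagents at this temperature.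

Step 3
Reactants: 5 2-bromo-1,3,5-trimethoxy-4,6-di(prop-2-yn-1-yl)benzene; 6 ethylene (2 equiv)
Product: 7 2-bromo-1,3,5-trimethoxy-4,6-bis(2-methylidenebut-3-en-1-yl)benzene
Conditions: ethylene (1 atm), second-generation Grubbs catalyst (H2IMes)(PCy3)Cl2Ru=CHPh (10 mol %), toluene, 80 °C
Reagents that add atoms: ethylene (second molecule), SMILES C=C
Why: Ethylene–alkyne cross enyne metathesis, in which each terminal alkyne takes up one molecule of ethylene: the ruthenium methylidene adds to the alkyne and the vinylcarbene is turned over by ethylene, so each propargyl group should become a 2-substituted buta-1,3-diene. This catalyst type is the one known to accept terminal alkynes that lack a propargylic heteroatom.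

Step 4
Reactants: 7 2-bromo-1,3,5-trimethoxy-4,6-bis(2-methylidenebut-3-en-1-yl)benzene; 8 vinylene carbonate (2 equiv)
Product: 9 5,5'-[(5-bromo-2,4,6-trimethoxy-1,3-phenylene)bis(methylene)]bis(cis-3a,4,7,7a-tetrahydro-1,3-benzodioxol-2-one), both ring fusions cis, racemic, one of two diastereomers drawn
Conditions: 8 (20 equiv, neat), BHT (5 mol %), argon, sealed tube, 170 °C
Reagents that add atoms: vinylene carbonate (second molecule), SMILES O=C1OC=CO1
Why: Thermal Diels–Alder reaction in which each of the two 2-substituted butadiene units of 7 takes up one molecule of the ring-locked cis-enediol carbonate 8; the closest known reaction type is the sealed-tube addition of vinylene carbonate to isoprene and other 2-alkylbutadienes. Both new bonds of a ring (C3–C4 and C5–C6) form in one concerted event that is suprafacial on diene and dienophile, so each outer ring closes by intermolecular [4+2] annulation of a four-carbon and a two-carbon unit and not by cyclization of a chain. The two new stereocentres of each ring (C4 and C5) are cis because they are the carbons of a (Z)-alkene held in a five-membered ring that adds through one face, so the carbonate is cis-fused. The relation between the two rings is not controlled and need not be, since all four centres are lost in step 6. The dienophile is symmetric, so no regiochemistry arises, and the unsubstituted diene termini leave no endo or exo question. The selectivity the step needs is twofold cycloaddition in preference to dimerization or polymerization of the diene; a large excess of 8 as the medium, a radical inhibitor, exclusion of oxygen and the easy s-cis conformation of a diene with only a 2-substituent should secure it. The aryl bromide, the methoxy groups and the CH2 bridges are inert under neutral thermal conditions.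

Step 5
Reactants: 9 5,5'-[(5-bromo-2,4,6-trimethoxy-1,3-phenylene)bis(methylene)]bis(cis-3a,4,7,7a-tetrahydro-1,3-benzodioxol-2-one)
Product: 10 4,4'-[(5-bromo-2,4,6-trimethoxy-1,3-phenylene)bis(methylene)]bis(cis-cyclohex-4-ene-1,2-diol)
Conditions: K2CO3 (0.2 equiv), MeOH, rt
Reagents that add atoms: none
Why: Base-catalysed transesterification of the two cyclic carbonates with methanol should release the cis-diols and dimethyl carbonate; no stereocentre is touched, and the alkenes, ethers and aryl bromide are inert.

Step 6
Reactants: 10 4,4'-[(5-bromo-2,4,6-trimethoxy-1,3-phenylene)bis(methylene)]bis(cis-cyclohex-4-ene-1,2-diol)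
Product: 12 4,4'-[(5-bromo-2,4,6-trimethoxy-1,3-phenylene)bis(methylene)]bis(benzene-1,2-diol), via bis(cyclohex-4-ene-1,2-dione) 11 (not isolated)
Conditions: (COCl)2 (4.4 equiv), DMSO (9 equiv), CH2Cl2, −78 °C; Et3N (12 equiv), −78 to 0 °C; degassed aq NaH2PO4 work-up under argon
Reagents that add atoms: none
Why: Swern oxidation of the four secondary alcohols should give the bis(1,2-dione) 11, each ring of which is the keto tautomer of a 4-substituted catechol, so the triethylamine present enolizes C3–H and C6–H and both rings aromatize without further oxidant, erasing the four stereocentres; only a small excess of activated sulfoxide is used so that little remains when the phenols appear.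

Step 7
Reactants: 12 4,4'-[(5-bromo-2,4,6-trimethoxy-1,3-phenylene)bis(methylene)]bis(benzene-1,2-diol)
Product: 13 2-bromo-4,6-bis[(3,4-dimethoxyphenyl)methyl]-1,3,5-trimethoxybenzene
Conditions: MeI (8 equiv), K2CO3 (8 equiv), acetone, reflux, argon
Reagents that add atoms: iodomethane, SMILES CI
Why: Williamson etherification of the four phenols (one MeI each) should turn the air-sensitive bis-catechol into a stable heptamethyl ether whose methoxy groups then direct bromination and metalation and are removed together at the end.

Step 8
Reactants: 13 2-bromo-4,6-bis[(3,4-dimethoxyphenyl)methyl]-1,3,5-trimethoxybenzene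
Product: 14 2-bromo-4,6-bis[(2-bromo-4,5-dimethoxyphenyl)methyl]-1,3,5-trimethoxybenzene
Conditions: NBS (2.05 equiv), MeCN, 0 °C to rt, dark
Reagents that add atoms: N-bromosuccinimide, SMILES O=C1CCC(=O)N1Br
Why: Electrophilic aromatic bromination, one NBS per outer ring; ring B has no free position, and each 4-alkyl-1,2-dimethoxybenzene ring should react at C2, para to the C5 methoxy group and ortho to the bridge, the established site for 3,4-dimethoxybenzyl compounds, while ionic conditions in the dark avoid benzylic radical bromination.

Step 9
Reactants: 14 2-bromo-4,6-bis[(2-bromo-4,5-dimethoxyphenyl)methyl]-1,3,5-trimethoxybenzene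
Product: 16 2-bromo-4,6-bis[(2,3-dibromo-4,5-dimethoxyphenyl)methyl]-1,3,5-trimethoxybenzene, via dilithio species 15 (not isolated)
Conditions: LiN(i-Pr)2 (3 equiv), THF, −78 °C, 1 h; BrCl2C–CCl2Br (3 equiv), −78 °C to rt
Reagents that add atoms: 1,2-dibromo-1,1,2,2-tetrachloroethane, SMILES ClC(Cl)(Br)C(Cl)(Cl)Br
Why: Deprotonative ortho-metalation with a lithium amide; in each outer ring C3–H is the only hydrogen flanked by bromine and a methoxy group and therefore the most acidic, as in the lithiation of 4-bromoveratrole or 5-bromo-1,3-benzodioxole between the two groups, and at −78 °C the ortho-bromoaryllithium 15 should survive long enough to take one bromine per ring from the polyhaloethane. A lithium amide, unlike an alkyllithium, does not exchange the three aryl bromides, and C6–H and the crowded CH2 bridges are less acidic.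

Step 10
Reactants: 16 2-bromo-4,6-bis[(2,3-dibromo-4,5-dimethoxyphenyl)methyl]-1,3,5-trimethoxybenzene
Product: 17 vidalol B, 2-bromo-4,6-bis[(2,3-dibromo-4,5-dihydroxyphenyl)methyl]benzene-1,3,5-triol
Conditions: BBr3 (12 equiv), CH2Cl2, −78 °C to rt; then H2O, 0 °C
Reagents that add atoms: none
Why: Lewis acid cleavage of all seven aryl methyl ethers by BBr3, the standard closing step for bromophenols; bromide attacks the methyl group of each boron-bound ether, the aryl bromides and CH2 bridges are untouched, and hydrolysis of the aryl borates should release the heptaphenol.

## Compound list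

1 | 2-bromo-1,3,5-trimethoxybenzene | COc1cc(OC)c(Br)c(OC)c1 | starting material
2 | formaldehyde (used as paraformaldehyde) | C=O | starting material
3 | 2-bromo-4,6-bis(chloromethyl)-1,3,5-trimethoxybenzene | COc1c(Br)c(OC)c(CCl)c(OC)c1CCl | intermediate
4 | ethynylmagnesium bromide | C#C[Mg]Br | starting material
5 | 2-bromo-1,3,5-trimethoxy-4,6-di(prop-2-yn-1-yl)benzene | COc1c(Br)c(OC)c(CC#C)c(OC)c1CC#C | intermediate
6 | ethylene | C=C | starting material
7 | 2-bromo-1,3,5-trimethoxy-4,6-bis(2-methylidenebut-3-en-1-yl)benzene | COc1c(Br)c(OC)c(CC(=C)C=C)c(OC)c1CC(=C)C=C | intermediate
8 | vinylene carbonate (1,3-dioxol-2-one) | O=C1OC=CO1 | starting material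
9 | 5,5'-[(5-bromo-2,4,6-trimethoxy-1,3-phenylene)bis(methylene)]bis(cis-3a,4,7,7a-tetrahydro-1,3-benzodioxol-2-one), one diastereomer drawn | COc1c(Br)c(OC)c(CC2=CC[C@@H]3OC(=O)O[C@@H]3C2)c(OC)c1CC1=CC[C@@H]2OC(=O)O[C@@H]2C1 | intermediate
10 | 4,4'-[(5-bromo-2,4,6-trimethoxy-1,3-phenylene)bis(methylene)]bis(cis-cyclohex-4-ene-1,2-diol), one diastereomer drawn | COc1c(Br)c(OC)c(CC2=CC[C@H](O)[C@H](O)C2)c(OC)c1CC1=CC[C@H](O)[C@H](O)C1 | intermediate
11 | 4,4'-[(5-bromo-2,4,6-trimethoxy-1,3-phenylene)bis(methylene)]bis(cyclohex-4-ene-1,2-dione) | COc1c(Br)c(OC)c(CC2=CCC(=O)C(=O)C2)c(OC)c1CC1=CCC(=O)C(=O)C1 | intermediate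
12 | 4,4'-[(5-bromo-2,4,6-trimethoxy-1,3-phenylene)bis(methylene)]bis(benzene-1,2-diol) | COc1c(Br)c(OC)c(Cc2ccc(O)c(O)c2)c(OC)c1Cc1ccc(O)c(O)c1 | intermediate
13 | 2-bromo-4,6-bis[(3,4-dimethoxyphenyl)methyl]-1,3,5-trimethoxybenzene | COc1c(Br)c(OC)c(Cc2ccc(OC)c(OC)c2)c(OC)c1Cc1ccc(OC)c(OC)c1 | intermediate
14 | 2-bromo-4,6-bis[(2-bromo-4,5-dimethoxyphenyl)methyl]-1,3,5-trimethoxybenzene | COc1c(Br)c(OC)c(Cc2cc(OC)c(OC)cc2Br)c(OC)c1Cc1cc(OC)c(OC)cc1Br | intermediate
15 | 2-bromo-4,6-bis[(2-bromo-3-lithio-4,5-dimethoxyphenyl)methyl]-1,3,5-trimethoxybenzene | COc1c(Br)c(OC)c(Cc2cc(OC)c(OC)c([Li])c2Br)c(OC)c1Cc1cc(OC)c(OC)c([Li])c1Br | intermediate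
16 | 2-bromo-4,6-bis[(2,3-dibromo-4,5-dimethoxyphenyl)methyl]-1,3,5-trimethoxybenzene | COc1c(Br)c(OC)c(Cc2cc(OC)c(OC)c(Br)c2Br)c(OC)c1Cc1cc(OC)c(OC)c(Br)c1Br | intermediate
17 | vidalol B, 2-bromo-4,6-bis[(2,3-dibromo-4,5-dihydroxyphenyl)methyl]benzene-1,3,5-triol | Oc1cc(Cc2c(O)c(Br)c(O)c(Cc3cc(O)c(O)c(Br)c3Br)c2O)c(Br)c(Br)c1O | target

## Step count and least certain steps

Total: 10 steps. Longest linear sequence: 10 steps (1 to 17).

Step 4 (key step). The likely failure is a competition: thermal or radical oligomerization of the diene units, and Diels–Alder dimerization between them, may consume 7 before the slow second addition of 8 is complete. The fallback sets out from 7 and returns at 9. Cheletropic addition of liquid SO2 (hydroquinone, sealed vessel, rt) should convert 7 into the storable 3,3'-[(5-bromo-2,4,6-trimethoxy-1,3-phenylene)bis(methylene)]bis(2,5-dihydrothiophene 1,1-dioxide) F1. F1 is then added in portions to neat 8 at 170 °C. Loss of SO2 releases each diene unit only in the presence of a large excess of dienophile, which should favour the formation of 9.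

Step 9. The metalation may be incomplete on one ring, 15 may lose LiBr to an aryne if the temperature rises, and deprotonation of a CH2 bridge may compete. The fallback sets out from 13 and returns at 16, using a carbonyl group to steer electrophilic bromination.
- Oxidation of both bridges of 13 with DDQ in aqueous dioxane should give (5-bromo-2,4,6-trimethoxy-1,3-phenylene)bis[(3,4-dimethoxyphenyl)methanone] F2.
- Exhaustive bromination with Br2 in AcOH should give (5-bromo-2,4,6-trimethoxy-1,3-phenylene)bis[(2,3-dibromo-4,5-dimethoxyphenyl)methanone] F3. The carbonyl group deactivates and shields its ortho position C6, so after C2 the second bromine should enter C3, meta to the carbonyl.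
- Ionic hydrogenation (Et3SiH, CF3CO2H) should reduce both diaryl ketones to CH2 and give 16.

Step 6. Incomplete fourfold oxidation would leave α-hydroxy ketones that aromatize by loss of water to monophenols, and surplus activated sulfoxide can alkylate the newly formed catechols at carbon. The fallback sets out from 7 and returns at 12; it brings the dione oxidation level in with the dienophile. Cycloaddition of 7 with 4,5-dichloro-1,3-dioxol-2-one under the conditions of step 4 should give 5,5'-[(5-bromo-2,4,6-trimethoxy-1,3-phenylene)bis(methylene)]bis(cis-3a,7a-dichloro-3a,4,7,7a-tetrahydro-1,3-benzodioxol-2-one) F4. Hydrolysis (NaHCO3, aqueous dioxane) opens the carbonates, the α-chloro alcohols collapse to the bis(1,2-dione) 11, and tautomerization should give 12 without any oxidant.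

Step 3. The ruthenium carbene may decay before both alkynes have reacted, or the alkyne may oligomerize, which would leave ene-yne mixtures. The fallback sets out from 3 and returns at 7. Buta-1,3-dien-2-ylmagnesium chloride F5 is prepared from 2-chlorobuta-1,3-diene and magnesium in THF. Copper-catalysed coupling of 3 with F5 (Li2CuCl4 catalyst, THF) attaches the complete diene unit to each CH2Cl group and should give 7 directly.

Step 1. The second chloromethylation may stall on a ring deactivated by bromine and the first CH2Cl group, the intermediate benzylic chloride may alkylate unreacted arene, or the acid may shift or remove the bromine of the electron-rich ring. The fallback sets out from 1 and returns at 5, bypassing 3.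
- Twofold Rieche formylation of 1 (Cl2CHOCH3, TiCl4, CH2Cl2) should give 5-bromo-2,4,6-trimethoxybenzene-1,3-dicarbaldehyde F6.
- Addition of 4 to both aldehydes should give 1,1'-(5-bromo-2,4,6-trimethoxy-1,3-phenylene)bis(prop-2-yn-1-ol) F7 as a mixture of diastereomers.
- Ionic deoxygenation (Et3SiH, BF3·OEt2, CH2Cl2, −78 °C), through a benzylic cation stabilized by the trimethoxyphenyl ring, should give 5.

## Further compounds

F1 | step 4 | 3,3'-[(5-bromo-2,4,6-trimethoxy-1,3-phenylene)bis(methylene)]bis(2,5-dihydrothiophene 1,1-dioxide) | COc1c(Br)c(OC)c(CC2=CCS(=O)(=O)C2)c(OC)c1CC1=CCS(=O)(=O)C1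
F2 | step 9 | (5-bromo-2,4,6-trimethoxy-1,3-phenylene)bis[(3,4-dimethoxyphenyl)methanone] | COc1c(Br)c(OC)c(C(=O)c2ccc(OC)c(OC)c2)c(OC)c1C(=O)c1ccc(OC)c(OC)c1
F3 | step 9 | (5-bromo-2,4,6-trimethoxy-1,3-phenylene)bis[(2,3-dibromo-4,5-dimethoxyphenyl)methanone] | COc1c(Br)c(OC)c(C(=O)c2cc(OC)c(OC)c(Br)c2Br)c(OC)c1C(=O)c1cc(OC)c(OC)c(Br)c1Br
F4 | step 6 | 5,5'-[(5-bromo-2,4,6-trimethoxy-1,3-phenylene)bis(methylene)]bis(cis-3a,7a-dichloro-3a,4,7,7a-tetrahydro-1,3-benzodioxol-2-one), one diastereomer drawn | COc1c(Br)c(OC)c(CC2=CC[C@]3(Cl)OC(=O)O[C@]3(Cl)C2)c(OC)c1CC1=CC[C@]2(Cl)OC(=O)O[C@]2(Cl)C1
F5 | step 3 | buta-1,3-dien-2-ylmagnesium chloride | C=CC(=C)[Mg]Cl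
F6 | step 1 | 5-bromo-2,4,6-trimethoxybenzene-1,3-dicarbaldehyde | COc1c(Br)c(OC)c(C=O)c(OC)c1C=O
F7 | step 1 | 1,1'-(5-bromo-2,4,6-trimethoxy-1,3-phenylene)bis(prop-2-yn-1-ol), mixture of diastereomers, configuration not defined | COc1c(Br)c(OC)c(C(O)C#C)c(OC)c1C(O)C#C
A1 | alternative 1 | 2-[(2,3-dibromo-4,5-dimethoxyphenyl)methyl]-3-ethoxycyclobut-2-en-1-one | CCOC1=C(Cc2cc(OC)c(OC)c(Br)c2Br)C(=O)C1
A2 | alternative 1 | 2,3-dibromo-1-(3-ethoxyprop-2-yn-1-yl)-4,5-dimethoxybenzene | CCOC#CCc1cc(OC)c(OC)c(Br)c1Br
A3 | alternative 1 | 2,4-bis[(2,3-dibromo-4,5-dimethoxyphenyl)methyl]-3,5-diethoxyphenol | CCOc1cc(O)c(Cc2cc(OC)c(OC)c(Br)c2Br)c(OCC)c1Cc1cc(OC)c(OC)c(Br)c1Br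
A4 | alternative 2 | 1,1'-(2,4,6-trimethoxy-1,3-phenylene)bis(3-bromoprop-2-yn-1-one) | COc1cc(OC)c(C(=O)C#CBr)c(OC)c1C(=O)C#CBr
A5 | alternative 2 | 2,3-bis(trimethylsilyloxy)buta-1,3-diene | C=C(O[Si](C)(C)C)C(=C)O[Si](C)(C)C
A6 | alternative 2 | 2,4-bis{[2-bromo-4,5-bis(trimethylsilyloxy)cyclohexa-1,4-dien-1-yl]carbonyl}-1,3,5-trimethoxybenzene | COc1cc(OC)c(C(=O)C2=C(Br)CC(O[Si](C)(C)C)=C(O[Si](C)(C)C)C2)c(OC)c1C(=O)C1=C(Br)CC(O[Si](C)(C)C)=C(O[Si](C)(C)C)C1
A7 | alternative 3 | 3-bromo-2-iodo-4,5-dimethoxyphenyl 4-chlorobenzenesulfonate | COc1cc(OS(=O)(=O)c2ccc(Cl)cc2)c(I)c(Br)c1OC
A8 | alternative 3 | 3-bromo-4,5-dimethoxybenzyne | COC1=CC#CC(Br)=C1OC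
A9 | alternative 3 | [(2,4,6-trimethoxy-1,3-phenylene)bis(methylene)]bis(magnesium chloride) | COc1cc(OC)c(C[Mg]Cl)c(OC)c1C[Mg]Cl
A10 | alternative 3 | 2,4-bis[(2,3-dibromo-4,5-dimethoxyphenyl)methyl]-1,3,5-trimethoxybenzene | COc1cc(OC)c(Cc2cc(OC)c(OC)c(Br)c2Br)c(OC)c1Cc1cc(OC)c(OC)c(Br)c1Br
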